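## The problem

Kweichowenol B (12) is a single cyclohexene ring with no fused or bridged partner, so nothing in the target itself relays stereochemistry, and every sp3 ring carbon carries oxygen. The numbering used throughout is C1 for the quaternary carbinol carbon, C7 for its benzoyloxymethyl carbon, C2=C3 for the alkene, C4 for the secondary benzoate carbon, and C5, C6 for the two CHOH carbons. β is the face of the C1 hydroxyl and α the opposite face.

The four stereocentres are 1β-OH (C7 α), 4α-OBz, 5β-OH and 6α-OH, i.e. (1R,4S,5S,6S). Every vicinal pair of oxygens is trans, and O1 and O4 are trans across the alkene. C6 is the centre least open to later correction, because it sits beside the fully substituted C1 and is closed to SN2. C4 (allylic) and C5 are ordinary secondary carbinols and can be inverted. A cis-fused acetal on O5/O6 can shield the α face at both C1 and C4, but it holds C5 in the wrong configuration, so its use must be paid for by an inversion at C5.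

Five oxygens have to end in two classes: O7 and O4 benzoylated, O1, O5 and O6 free. The benzoates do not survive alkoxide or hydroxide (cleavage, O4→O5 and O7→O6 acyl shifts). The tertiary allylic alcohol and the allylic benzoate do not survive strong acid, the oxygenated ring aromatises by elimination if pushed, and the diene intermediates dimerise on standing.

The enabling feature is that C1 and C4 both bear oxygen and flank C2=C3. A 2-ene-1,4-dioxygen unit is the retron of a [4+2] adduct of O2 across a C1=C2–C3=C4 diene. What then remains is a C5/C6 glycol next to a 1-substituted diene with C6 configured as in 12, which is the cis-dihydrodiol that microbial dioxygenation makes from a monosubstituted benzene.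

## Retrosynthesis

**C5–O (12 ⇒ 10 ⇒ 9).** The 5β-hydroxyl is traced through nitrite ester 11 to the 5α-triflate 10, and so to the 5-epimer 9, in which O5 and O6 are cis. Two neighbouring cuts were weighed. Closing a 4β,5β-oxirane from a 4β-hydroxyl and opening it at allylic C4 with benzoate would give both inversions from one activation, but it needs the same C5-selective sulfonylation beside a free C4–OH and ends on an acid-labile vinyl oxirane. An oxidation–reduction at C5 would put a ketone next to the allylic, benzoyloxy-bearing C4 and invite aromatisation. The displacement asks three things of the forward chemistry: sulfonylation at O5 only (O6 is neopentyl-like, O1 tertiary), an oxygen nucleophile that leaves a free hydroxyl without ester cleavage (nitrite), and no neighbouring-group detour (the C4 benzoate is cis to the leaving group and cannot bridge). Precursor 9 is simpler where it counts, because its cis O5/O6 pair can be carried as one acetal.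

**Acetal C–O bonds (9 ⇒ 8).** Tying O5 and O6 into an isopropylidene acetal reduces the protecting-group problem to one group. It leaves the tertiary O1 as the only free hydroxyl in 8, and it is the element that controls the faces earlier on. The forward step has to be an acid hydrolysis mild enough to spare the allylic benzoate, the tertiary allylic alcohol and the O4/O5 acyl position.

**C4–O (8 ⇒ 7).** The C4 benzoate C–O bond is cut with inversion, leading back to the 4β-alcohol 7. A Mitsunobu esterification installs the final ester and corrects C4 in one step. Acylation with retention followed by a separate inversion, or an oxidation–reduction detour, would cost two or three steps (the latter is kept in reserve). The forward reaction needs the C4–OH to be the only hydroxyl that can be activated, which holds because the other one is tertiary.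

**O–O (7 ⇒ 6).** The cis-2-ene-1,4-diol 7 is the reduced form of the 1,4-endoperoxide 6. Reduction must cleave only the O–O bond, so that both carbinol configurations pass unchanged.

**C1–O and C4–O (6 ⇒ 5), the key cut.** Removing O2 from 6 gives the cyclohexa-1,3-diene acetonide 5. One cycloaddition forms both C–O bonds, the quaternary C1, the C2=C3 alkene and the 1β,4β configuration. Stepwise alternatives (epoxidation plus allylic substitution, or addition of a C7 nucleophile to a C1 ketone) need two or three steps and control C1 less well. The precursor loses two stereocentres and two oxygens. The forward step must be fully anti to the acetal and must be a cycloaddition, not an ene reaction.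

**Ester C–O and C1–C7 (5 ⇒ 4 ⇒ 2 + 3).** The benzoate is put on the primary carbinol of 4, and C1–C7 is cut to the alkenyl bromide 2 and (tributylstannyl)methanol 3. This adds the one missing carbon at the right oxidation level in a single coupling. It also allows the purchasable bromobenzene-derived diol to stand in for a benzyl-alcohol-derived diol that is not a catalogue item.

**Acetal (2 ⇒ 1).** Acetonide 2 comes from commercial (1S,2S)-3-bromocyclohexa-3,5-diene-1,2-diol 1. Its C2 carbinol becomes C6 of the target with the correct configuration, and no later step touches it.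

## Roads not taken

**Alternative 1:** The cut is the C1–C7 bond, made last on a preformed ring. The matching enantiomer of conduritol B, A1 (C2-symmetric, all-trans tetrol), would be converted into enone A2 (C1 ketone, 4-O-PMB, 5,6-O-disiloxane). In the forward key step dimethylsulfonium methylide would add to the C1 carbonyl of A2 from the axial (α) direction and close the spiro-oxirane A3, forming C1–C7 and C7–O. Benzoate opening at C7, PMB removal, C4 benzoylation and desilylation would follow.
- Merits: the 4α,5β,6α triad is bought intact, so no inversion is needed. The two allylic hydroxyls of A1 are homotopic, so mono-protection raises no site question. Oxirane opening sets the C7 ester and frees the tertiary alcohol in one step.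
- Weak points: enantiopure A1 is itself a multistep target. Three different masks must be placed on four similar hydroxyls. The ylide is a base acting on an enone with a β-silyloxy group, which can eliminate toward a phenol. The C1 configuration depends on axial attack next to a bulky silyloxy group.
- Comparison: this road is better in needing no inversion. The chosen plan offsets its two inversions with a shorter path to enantiopure material, a single protecting group, and a C1 configuration set by a rigid acetal instead of a conformational preference.

**Alternative 2:** The cut is the ring bond C3–C4. A pentose-derived open chain, the Z-iodoalkenyl aldehyde A4, would be cyclised with CrCl2 (divalent chromium) and catalytic NiCl2 in a Nozaki–Hiyama–Kishi reaction. The alkenylchromium species adds to the C4 aldehyde and gives cyclohexene-1,4-diol A5.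
- Merits: C5 and C6 come from the chiral pool already trans. There is no photochemistry, no tin and no inversion if the closure is selective. Open-chain intermediates lend themselves to analogues.
- Weak points: the quaternary C1 has to be built with stereocontrol in an acyclic ketone addition. The Z-iodoalkene must be made and kept. The new C4 carbinol arises in the ring closure with no element that clearly favours the α-alcohol. Chromium is used in excess. After A5 four further steps remain to sort three protecting-group types.
- Comparison: realistically this is several steps longer than the chosen plan and has two stereocentres under weak control. Its only advantage is independence from the enzymatic diol, which does not outweigh that.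

**Alternative 3:** No carbon–carbon bond is cut. 4-Hydroxybenzyl alcohol A6 would be dearomatised and protected to the achiral para-quinol dienone A7. In the forward key step 9-amino-9-deoxy-epi-quinidine trifluoroacetate and H2O2 would epoxidise one enantiotopic alkene, forming C5–O and C6–O and making C1 stereogenic in epoxy enone A8. Reduction of the C4 ketone to the α-alcohol, benzoylation, hydrolytic opening of the oxirane at C5 with inversion, and desilylation would finish the route.
- Merits: this is the shortest road on paper, about one step fewer than the chosen plan, from an achiral commodity. The 5,6-trans glycol comes from oxirane opening with no separate inversion, and no tin is used.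
- Weak points: the catalyst must choose between two enantiotopic alkenes and also between the face cis to CH2OBz and the face cis to the silyloxy group, so four epoxides are possible. Iminium activation of a hindered, cross-conjugated ketone and over-epoxidation are open questions. The C4 reduction and the site of oxirane opening must also both go the right way.
- Comparison: in step economy and reagent profile this road is as good or better. The chosen plan sets against it an absolute configuration that is purchased instead of induced, and a face selectivity that comes from a rigid substrate with close analogy. If the catalytic step of Alternative 3 fails, no stereochemical fallback remains.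

Key step: step 4

Assumption: commercial diol 1 is enantiopure (1S,2S); all absolute configuration in the route derives from it.

## Route

Step 1
Reactants: 1 (1S,2S)-3-bromocyclohexa-3,5-diene-1,2-diol
Product: 2 (3aS,7aS)-4-bromo-2,2-dimethyl-3a,7a-dihydro-1,3-benzodioxole
Conditions: 2,2-dimethoxypropane, p-toluenesulfonic acid monohydrate (cat.), acetone, 0 °C to rt
Reagents that add atoms: 2,2-dimethoxypropane, COC(C)(C)OC
Why: Acid-catalysed acetal exchange (ketalisation): only the cis-vicinal diol can close the five-membered dioxolane, no stereocentre is touched, and brief exposure to catalytic acid in the cold avoids dehydration of the diene diol to a bromophenol.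

Step 2
Reactants: 2 (3aS,7aS)-4-bromo-2,2-dimethyl-3a,7a-dihydro-1,3-benzodioxole; 3 (tributylstannyl)methanol
Product: 4 [(3aR,7aS)-2,2-dimethyl-3a,7a-dihydro-1,3-benzodioxol-4-yl]methanol
Conditions: Pd(PPh3)4 (5 mol %), 1,4-dioxane (degassed), 80 °C
Reagents that add atoms: none
Why: Stille cross-coupling: oxidative addition of the alkenyl bromide to zerovalent palladium, transfer of the oxygen-activated hydroxymethyl group from tin in preference to butyl, and reductive elimination form C1–C7 with the diene and both stereocentres unchanged; hydroxymethylation of sp2 halides with this stannane is an established use of the reaction.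

Step 3
Reactants: 4 [(3aR,7aS)-2,2-dimethyl-3a,7a-dihydro-1,3-benzodioxol-4-yl]methanol
Product: 5 [(3aR,7aS)-2,2-dimethyl-3a,7a-dihydro-1,3-benzodioxol-4-yl]methyl benzoate (diene acetonide; in the C1–C7 numbering C1=C2–C3=C4 diene with α-oxygens at C5 and C6)
Conditions: BzCl, Et3N, 4-(dimethylamino)pyridine (cat.), CH2Cl2, 0 °C
Reagents that add atoms: benzoyl chloride, O=C(Cl)c1ccccc1
Why: Nucleophile-catalysed O-acylation of the only hydroxyl; basic, anhydrous conditions protect the acid-labile dienyl acetal, and the C7 benzoate is the one that stays in the target.

Step 4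
Reactants: 5 [(3aR,7aS)-2,2-dimethyl-3a,7a-dihydro-1,3-benzodioxol-4-yl]methyl benzoate
Product: 6 [(1R,4R,5R,6S)-1,4-epidioxy-5,6-(isopropylidenedioxy)cyclohex-2-en-1-yl]methyl benzoate (C1–C7 numbering; O–O bridge on the β face at C1 and C4, acetonide on the α face)
Conditions: O2, 5,10,15,20-tetraphenylporphyrin (cat.), visible light, CH2Cl2, −30 °C
Reagents that add atoms: dioxygen, O=O
Why: Energy transfer from the excited porphyrin generates singlet oxygen, which adds as the 2π partner to the s-cis C1=C2–C3=C4 diene in a concerted suprafacial [4+2] cycloaddition, the reaction type long established for cyclohexa-1,3-dienes and for arene cis-dihydrodiol acetonides. Both C–O bonds (C1–O and C4–O) form in this one event, the unsaturation moves to C2=C3, and the six-membered 1,2-dioxine ring of the 2,3-dioxabicyclo[2.2.2]oct-5-ene closes by the cycloaddition itself, not by a separate cyclisation. The two new stereocentres C1 and C4 are set together by the cis-fused dioxolane on C5/C6, which covers the α face with its oxygens and one methyl group, so that oxygen is delivered to the β face at both termini, C6 controlling C1 and C5 controlling C4. The suprafacial mode makes the C1 and C4 oxygens cis to each other, and the anti relation to O6 is the 1,6-trans relation of the target. The step needs β over α attack, which the rigid acetal secures, and [4+2] over the ene mode at the C7 methylene or ring hydrogens, which the locked s-cis diene and the low temperature favour. It also needs cycloaddition to outrun thermal dimerisation of 5, for which the diene is used fresh in dilute cold solution. C1 carries no hydrogen, so only C4–H is open to base-induced fragmentation, and 6 is therefore handled cold and free of amines.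

Step 5
Reactants: 6 [(1R,4R,5R,6S)-1,4-epidioxy-5,6-(isopropylidenedioxy)cyclohex-2-en-1-yl]methyl benzoate
Product: 7 [(1R,4R,5S,6S)-1,4-dihydroxy-5,6-(isopropylidenedioxy)cyclohex-2-en-1-yl]methyl benzoate (1β-OH, 4β-OH, acetonide α)
Conditions: thiourea (2 equiv), MeOH, 0 °C to rt
Reagents that add atoms: none
Why: Thiourea reduction of a dialkyl peroxide: sulfur attacks the O–O bond and no C–O bond is broken, so both carbinol configurations are retained and the cis-2-ene-1,4-diol results; ester, acetal and alkene are inert to the reagent.

Step 6
Reactants: 7 [(1R,4R,5S,6S)-1,4-dihydroxy-5,6-(isopropylidenedioxy)cyclohex-2-en-1-yl]methyl benzoate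
Product: 8 [(1R,4S,5S,6S)-4-(benzoyloxy)-1-hydroxy-5,6-(isopropylidenedioxy)cyclohex-2-en-1-yl]methyl benzoate (1β-OH, 4α-OBz, acetonide α)
Conditions: PPh3, diisopropyl azodicarboxylate, BzOH, THF, 0 °C to rt
Reagents that add atoms: benzoic acid, O=C(O)c1ccccc1
Why: Mitsunobu reaction: only the secondary allylic C4–OH is activated as the alkoxyphosphonium ion (the tertiary C1–OH is too hindered), and benzoate displaces it by SN2 with inversion, placing the final ester on the α face in one step. The C1–OH lies on the face of the leaving group and cannot close an ether, and direct substitution is preferred over SN2' because C2 is shielded by the quaternary C1.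

Step 7
Reactants: 8 [(1R,4S,5S,6S)-4-(benzoyloxy)-1-hydroxy-5,6-(isopropylidenedioxy)cyclohex-2-en-1-yl]methyl benzoate
Product: 9 [(1R,4S,5R,6S)-4-(benzoyloxy)-1,5,6-trihydroxycyclohex-2-en-1-yl]methyl benzoate (1β-OH, 4α-OBz, 5α-OH, 6α-OH; the 5-epimer of the target)
Conditions: AcOH–H2O (4:1), 50 °C
Reagents that add atoms: none
Why: Acid-catalysed acetal hydrolysis; dilute acetic acid opens the cis-fused dioxolane but is too weak to ionise the tertiary allylic alcohol or the allylic benzoate or to drive O4→O5 acyl transfer quickly, and no stereocentre is involved.

Step 8
Reactants: 9 [(1R,4S,5R,6S)-4-(benzoyloxy)-1,5,6-trihydroxycyclohex-2-en-1-yl]methyl benzoate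
Product: 10 [(1R,4S,5R,6S)-4-(benzoyloxy)-1,6-dihydroxy-5-(trifluoromethanesulfonyloxy)cyclohex-2-en-1-yl]methyl benzoate (5α-OTf)
Conditions: Tf2O (1.05 equiv), pyridine, CH2Cl2, −40 to −20 °C; cold aqueous work-up, used crude
Reagents that add atoms: trifluoromethanesulfonic anhydride, O=S(=O)(OS(=O)(=O)C(F)(F)F)C(F)(F)F
Why: Kinetic O-sulfonylation: with one equivalent of anhydride in the cold the triflyl group should go to C5–OH, the only unhindered secondary hydroxyl, because C6–OH is flanked by the fully substituted C1 and C1–OH is tertiary; the configuration at C5 is unchanged at this stage.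

Step 9
Reactants: 10 [(1R,4S,5R,6S)-4-(benzoyloxy)-1,6-dihydroxy-5-(trifluoromethanesulfonyloxy)cyclohex-2-en-1-yl]methyl benzoate
Product: 12 kweichowenol B [(1R,4S,5S,6S)-4-(benzoyloxy)-1,5,6-trihydroxycyclohex-2-en-1-yl]methyl benzoate, via C5 β-nitrite ester 11 (not isolated)
Conditions: n-Bu4NNO2, MeCN, 0 °C to rt; then H2O
Reagents that add atoms: tetrabutylammonium nitrite, CCCC[N+](CCCC)(CCCC)CCCC.[O-]N=O
Why: Lattrell–Dax inversion: nitrite attacks C5 through oxygen from the β face in an SN2 displacement of triflate, and the nitrite ester 11 is hydrolysed on aqueous work-up, giving the 5β-alcohol with no ester cleavage. The cis C4 benzoate cannot participate because it is on the face of the leaving group, a flanking ester of this kind is the arrangement in which this inversion works best on pyranosides, and C6 and C1 are not touched.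

## Compound list

1 | (1S,2S)-3-bromocyclohexa-3,5-diene-1,2-diol | BrC1=CC=C[C@H](O)[C@@H]1O | starting material
2 | (3aS,7aS)-4-bromo-2,2-dimethyl-3a,7a-dihydro-1,3-benzodioxole | BrC1=CC=C[C@@H]2OC(C)(C)O[C@H]12 | intermediate
3 | (tributylstannyl)methanol | CCCC[Sn](CCCC)(CCCC)CO | starting material
4 | [(3aR,7aS)-2,2-dimethyl-3a,7a-dihydro-1,3-benzodioxol-4-yl]methanol | OCC1=CC=C[C@@H]2OC(C)(C)O[C@H]12 | intermediate
5 | [(3aR,7aS)-2,2-dimethyl-3a,7a-dihydro-1,3-benzodioxol-4-yl]methyl benzoate | O=C(OCC1=CC=C[C@@H]2OC(C)(C)O[C@H]12)c1ccccc1 | intermediate
6 | [(1R,4R,5R,6S)-1,4-epidioxy-5,6-(isopropylidenedioxy)cyclohex-2-en-1-yl]methyl benzoate (endoperoxide, O–O β, acetonide α) | O=C(OC[C@@]12C=C[C@@H](OO1)[C@@H]3OC(C)(C)O[C@H]23)c1ccccc1 | intermediate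
7 | [(1R,4R,5S,6S)-1,4-dihydroxy-5,6-(isopropylidenedioxy)cyclohex-2-en-1-yl]methyl benzoate | O=C(OC[C@]1(O)C=C[C@@H](O)[C@@H]2OC(C)(C)O[C@H]12)c1ccccc1 | intermediate
8 | [(1R,4S,5S,6S)-4-(benzoyloxy)-1-hydroxy-5,6-(isopropylidenedioxy)cyclohex-2-en-1-yl]methyl benzoate | O=C(OC[C@]1(O)C=C[C@H](OC(=O)c2ccccc2)[C@@H]3OC(C)(C)O[C@H]13)c1ccccc1 | intermediate
9 | [(1R,4S,5R,6S)-4-(benzoyloxy)-1,5,6-trihydroxycyclohex-2-en-1-yl]methyl benzoate | O=C(OC[C@]1(O)C=C[C@H](OC(=O)c2ccccc2)[C@H](O)[C@@H]1O)c1ccccc1 | intermediate
10 | [(1R,4S,5R,6S)-4-(benzoyloxy)-1,6-dihydroxy-5-(trifluoromethanesulfonyloxy)cyclohex-2-en-1-yl]methyl benzoate | O=C(OC[C@]1(O)C=C[C@H](OC(=O)c2ccccc2)[C@H](OS(=O)(=O)C(F)(F)F)[C@@H]1O)c1ccccc1 | intermediate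
11 | [(1R,4S,5S,6S)-4-(benzoyloxy)-1,6-dihydroxy-5-(nitrosooxy)cyclohex-2-en-1-yl]methyl benzoate (not isolated) | O=C(OC[C@]1(O)C=C[C@H](OC(=O)c2ccccc2)[C@@H](ON=O)[C@@H]1O)c1ccccc1 | intermediate
12 | kweichowenol B, [(1R,4S,5S,6S)-4-(benzoyloxy)-1,5,6-trihydroxycyclohex-2-en-1-yl]methyl benzoate | O=C(OC[C@]1(O)C=C[C@H](OC(=O)c2ccccc2)[C@@H](O)[C@@H]1O)c1ccccc1 | target

## Step count and least certain steps

Total step count: 9. Longest linear sequence: 9 steps (1 to 12); stannane 3 is a purchased one-carbon reagent.

**Step 4 (key step).**
- What may go wrong: loss of material to processes that compete with or follow the cycloaddition. These are hydrogen abstraction in the ene mode at the C7 methylene, thermal dimerisation of diene 5 before it meets singlet oxygen, and fragmentation of the peroxide by removal of C4–H on contact with base or silica during isolation. Leakage to the α face is the least likely of the failures because of the rigid acetal.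
- Fallback (peroxide-free, stepwise polar oxygenation), from 4 back to 7: the C7 hydroxyl of 4 directs epoxidation by t-BuOOH with catalytic VO(acac)2 to C1=C2 on the β face, away from the acetal, giving the 1β,2β-epoxy alcohol F1. Benzoylation of the primary hydroxyl gives the epoxy benzoate F2. Pd(PPh3)4 (zerovalent palladium) with acetic acid opens the vinyl oxirane through a π-allyl complex with double inversion, i.e. net retention, which puts acetate at C4 cis to the C1 oxygen in the 4β-acetate F3. Mg(OMe)2 in methanol removes the secondary acetate in preference to the hindered primary benzoate and returns 7.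

**Step 8.**
- What may go wrong: sulfonylation spreading to O6 or to both secondary hydroxyls, since the choice rests on a steric difference alone, and base-promoted benzoyl migration from O4 to the cis O5 before the anhydride arrives.
- Fallback (both oxygens activated at once, the site chosen by the displacement), from 9 to 12: SOCl2 and Et3N give the 5α,6α-cyclic sulfite F4. Catalytic RuCl3 with NaIO4 at 0 °C and short contact (to spare the ring alkene) gives the cyclic sulfate F5. CsOAc in DMF opens it at C5 with inversion, because C6 is neopentyl-like, to the 5β-acetate 6α-sulfate cesium salt F6. Catalytic H2SO4 in wet THF cleaves the sulfate monoester to the 5-O-acetyl derivative of the target F7. HCl in methanol removes the acetate in the presence of the two benzoates and gives 12.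

**Step 9.**
- What may go wrong: E2 loss of the triflate toward C4, whose hydrogen is allylic, geminal to the benzoate and anti to the leaving group, followed by aromatisation; or attack of the ambident nitrite through nitrogen.
- Fallback (non-basic halide, then an epoxide relay), from 10 to 12: LiBr in acetone gives the 5β-bromide F8 by SN2. The bromine is then syn to both neighbouring hydrogens, which shuts off anti elimination. K2CO3 in MeCN lets the trans O6 close the 5α,6α-oxirane F9 (second inversion at C5). Dilute HClO4 in aqueous THF opens it with water at C5 from the β face (third inversion; C6 is neopentyl-like and the cis C4 benzoate cannot participate), giving 12.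

**Step 6.**
- What may go wrong: the nucleophile has to enter on the α face next to the acetal, so activation may end in SN2' attack at C2, in elimination to a dienyl system, or in recovered alcohol.
- Fallback (oxidation state change instead of substitution), from 6 to 8: Et3N in CH2Cl2 fragments the peroxide (Kornblum–DeLaMare; C4–H is the only hydrogen available) to the 1β-hydroxy-4-enone F10. NaBH4 with CeCl3·7H2O (Luche) delivers hydride to the β face, anti to the acetal, giving the 4α-alcohol F11. BzCl in pyridine acylates the secondary hydroxyl beside the tertiary one and gives 8.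

**Step 2.**
- What may go wrong: slow transfer of the hydroxymethyl group at the temperature required, during which the diene dimerises, butyl is transferred instead, or the stannane is protonated.
- Fallback (carbonylation–reduction), from 2 to 4: Pd(OAc)2 with PPh3 under CO in MeOH–Et3N converts the alkenyl bromide into the methyl ester F12, and i-Bu2AlH at −78 °C reduces it to 4.

## Further compounds

F1 | step 4 | 1β,2β-epoxide of 4: [(1β,2β)-epoxy-5α,6α-(isopropylidenedioxy)cyclohex-3-en-1-yl]methanol | OC[C@]12O[C@H]1C=C[C@@H]3OC(C)(C)O[C@H]23
F2 | step 4 | benzoate of F1 | O=C(OC[C@]12O[C@H]1C=C[C@@H]3OC(C)(C)O[C@H]23)c1ccccc1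
F3 | step 4 | 4β-O-acetyl derivative of 7 | O=C(OC[C@]1(O)C=C[C@@H](OC(C)=O)[C@@H]2OC(C)(C)O[C@H]12)c1ccccc1
F4 | step 8 | 5α,6α-cyclic sulfite of 9 | O=C(OC[C@]1(O)C=C[C@H](OC(=O)c2ccccc2)[C@@H]3OS(=O)O[C@H]13)c1ccccc1
F5 | step 8 | 5α,6α-cyclic sulfate of 9 | O=C(OC[C@]1(O)C=C[C@H](OC(=O)c2ccccc2)[C@@H]3OS(=O)(=O)O[C@H]13)c1ccccc1
F6 | step 8 | 5β-acetate 6α-sulfate, cesium salt | O=C(OC[C@]1(O)C=C[C@H](OC(=O)c2ccccc2)[C@@H](OC(C)=O)[C@@H]1OS(=O)(=O)[O-])c1ccccc1.[Cs+]
F7 | step 8 | 5-O-acetylkweichowenol B | O=C(OC[C@]1(O)C=C[C@H](OC(=O)c2ccccc2)[C@@H](OC(C)=O)[C@@H]1O)c1ccccc1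
F8 | step 9 | 5β-bromo-5-deoxy compound (1β-OH, 4α-OBz, 6α-OH) | O=C(OC[C@]1(O)C=C[C@H](OC(=O)c2ccccc2)[C@@H](Br)[C@@H]1O)c1ccccc1
F9 | step 9 | 5α,6α-epoxide (1β-OH, 4α-OBz) | O=C(OC[C@]1(O)C=C[C@H](OC(=O)c2ccccc2)[C@@H]3O[C@H]13)c1ccccc1
F10 | step 6 | 1β-hydroxy-4-oxo enone with 5α,6α-acetonide | O=C(OC[C@]1(O)C=CC(=O)[C@@H]2OC(C)(C)O[C@H]12)c1ccccc1
F11 | step 6 | 4α-alcohol (4-epimer of 7) | O=C(OC[C@]1(O)C=C[C@H](O)[C@@H]2OC(C)(C)O[C@H]12)c1ccccc1
F12 | step 2 | methyl (3aR,7aS)-2,2-dimethyl-3a,7a-dihydro-1,3-benzodioxole-4-carboxylate | COC(=O)C1=CC=C[C@@H]2OC(C)(C)O[C@H]12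
A1 | alternative 1 | conduritol B, enantiomer with 1β,4α,5β,6α hydroxyls | O[C@H]1C=C[C@H](O)[C@@H](O)[C@@H]1O
A2 | alternative 1 | C1 enone, 4α-O-PMB, 5β,6α-O-(tetraisopropyldisiloxane-1,3-diyl) | O=C1C=C[C@H](OCc2ccc(OC)cc2)[C@@H](O[Si]3(C(C)C)C(C)C)[C@@H]1O[Si](C(C)C)(C(C)C)O3
A3 | alternative 1 | spiro-oxirane at C1 (oxirane O β, C7 α), 4-O-PMB, 5,6-O-disiloxane | O1C[C@]21C=C[C@H](OCc3ccc(OC)cc3)[C@@H](O[Si]4(C(C)C)C(C)C)[C@@H]2O[Si](C(C)C)(C(C)C)O4
A4 | alternative 2 | Z-iodoalkenyl aldehyde, 5,6-di-O-PMB, C1 tertiary alcohol, C7 O-TBDPS | CC(C)(C)[Si](c1ccccc1)(c1ccccc1)OC[C@](O)(/C=C\I)[C@@H](OCc1ccc(OC)cc1)[C@H](OCc1ccc(OC)cc1)C=O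
A5 | alternative 2 | cyclohexene-1,4-diol, 5,6-di-O-PMB, C7 O-TBDPS | CC(C)(C)[Si](c1ccccc1)(c1ccccc1)OC[C@]1(O)C=C[C@H](O)[C@@H](OCc2ccc(OC)cc2)[C@@H]1OCc1ccc(OC)cc1
A6 | alternative 3 | 4-hydroxybenzyl alcohol | OCc1ccc(O)cc1
A7 | alternative 3 | 4-(benzoyloxymethyl)-4-(triethylsilyloxy)cyclohexa-2,5-dienone | O=C(OCC1(O[Si](CC)(CC)CC)C=CC(=O)C=C1)c1ccccc1
A8 | alternative 3 | epoxy enone: C4 ketone, 5α,6α-oxirane, 1β-OSiEt3 | O=C(OC[C@]1(O[Si](CC)(CC)CC)C=CC(=O)[C@@H]2O[C@H]12)c1ccccc1
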